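## Retrosynthetic overview

1. Only the tetronic acid ring is built, and it is built last; the furan ring arrives intact in cheap furan-3-ylmethanol.
2. The tetronic acid is opened along its presumed biosynthetic end game (C21 hydroxylation of a 22-oxo-24-oate, then lactonisation), giving an acyclic β-keto ester. In the forward sense its dianion is hydroxylated enantioselectively at C21 by a chiral N-sulfonyloxaziridine and lactonises in the same flask.
3. The β-keto ester is cut at C20–C21: γ-alkylation of the dianion of ethyl 2-methylacetoacetate with a C20 (E)-allylic bromide.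
4. The allylic bromide comes from oxidation of the terminal (E)-methyl group of ambliofuran with SeO2, echoing terminal oxidation of the prenyl chain.
5. Ambliofuran comes from copper-catalysed coupling of the 3-furylmethyl Grignard reagent with (2E,6E)-farnesyl bromide, which supplies all three E alkenes.

Assumption: the dienolate terminus is taken to respond to the camphor-derived oxaziridine as the (Z)-enolates of alkyl aryl ketones do, where the (2R,8aS) reagent gives (S) alcohols; on that basis the (2S,8aR) reagent is used to obtain (R), and if the sense proves opposite the mirror-image reagent is used in the same step.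

## Route

Step 1
Reactants: 1 furan-3-ylmethanol
Product: 3 3-(chloromethyl)furan, via furan-3-ylmethyl methanesulfonate 2 (not isolated)
Conditions: MsCl (1.1 equiv), LiCl (1.5 equiv), 2,4,6-collidine (1.2 equiv), DMF, 0 °C, 2 h; pentane extraction, dried solution used at once
Reagents that add atoms: lithium chloride, [Li+].[Cl-]
Why: Collington–Meyers chlorination, in which the mesylate formed in the flask is displaced by chloride (SN2) under buffered, acid-free conditions that spare the furan; no stereocenter is involved.

Step 2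
Reactants: 3 3-(chloromethyl)furan; 4 (2E,6E)-farnesyl bromide [(2E,6E)-1-bromo-3,7,11-trimethyldodeca-2,6,10-triene]
Product: 6 3-[(3E,7E)-4,8,12-trimethyltrideca-3,7,11-trien-1-yl]furan (ambliofuran), via (furan-3-ylmethyl)magnesium chloride 5 (not isolated)
Conditions: Mg turnings, THF, 0 → 25 °C; then added to 4 and Li2CuCl4 (3 mol %), THF, 0 °C
Reagents that add atoms: none
Why: Grignard formation followed by Li2CuCl4-catalysed Kochi-type sp3–sp3 cross-coupling at the primary allylic carbon, which joins the furylmethyl carbon to C1 of the farnesyl unit without allylic transposition and keeps both E alkenes; no stereocenter is involved.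

Step 3
Reactants: 6 ambliofuran
Product: 7 (2E,6E,10E)-13-(furan-3-yl)-2,6,10-trimethyltrideca-2,6,10-trien-1-ol
Conditions: SeO2 (0.2 equiv), t-BuOOH (2 equiv), salicylic acid (0.1 equiv), CH2Cl2, 0 → 23 °C, stopped near 60 % conversion, recovered 6 recycled
Reagents that add atoms: selenium dioxide, O=[Se]=O (delivers the oxygen and is regenerated by tert-butyl hydroperoxide, CC(C)(C)OO)
Why: Sharpless catalytic SeO2 allylic oxidation (ene reaction, then [2,3]-sigmatropic shift) attacks the (E)-methyl group of the terminal, least hindered trisubstituted alkene and gives the (E)-allylic alcohol, a laboratory counterpart of terminal oxidation of the prenyl chain; no stereocenter is involved.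

Step 4
Reactants: 7 (2E,6E,10E)-13-(furan-3-yl)-2,6,10-trimethyltrideca-2,6,10-trien-1-ol
Product: 8 3-[(3E,7E,11E)-13-bromo-4,8,12-trimethyltrideca-3,7,11-trien-1-yl]furan
Conditions: CBr4 (1.2 equiv), PPh3 (1.25 equiv), CH2Cl2, −20 → 0 °C; pentane/silica plug, used without storage
Reagents that add atoms: carbon tetrabromide, BrC(Br)(Br)Br
Why: Appel reaction (SN2 on the alkoxyphosphonium ion) converts the primary allylic alcohol into the bromide under neutral conditions, without allylic shift, loss of E geometry or harm to the furan.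

Step 5
Reactants: 8 3-[(3E,7E,11E)-13-bromo-4,8,12-trimethyltrideca-3,7,11-trien-1-yl]furan; 9 ethyl 2-methyl-3-oxobutanoate (ethyl 2-methylacetoacetate)
Product: 11 ethyl (6E,10E,14E)-17-(furan-3-yl)-2,6,10,14-tetramethyl-3-oxoheptadeca-6,10,14-trienoate (mixture at C2), via acetoacetate dilithium dienolate 10 (not isolated)
Conditions: 9 (1.5 equiv), LiN(iPr)2 (3.1 equiv, commercial solution), THF, 0 °C, 30 min; −78 °C, add 8; → 0 °C; cold 1 M HCl to pH 5
Reagents that add atoms: none
Why: Weiler dianion alkylation, in which the terminal carbanion of the β-keto ester dianion is the most nucleophilic site and displaces the primary allylic bromide (SN2) to form the C20–C21 bond; the C2 center is formed as a mixture but becomes sp2 in the final ring, and the amide base does not metalate the furan.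

Step 6
Reactants: 11 ethyl (6E,10E,14E)-17-(furan-3-yl)-2,6,10,14-tetramethyl-3-oxoheptadeca-6,10,14-trienoate
Product: 14 (5R)-5-[(2E,6E,10E)-13-(furan-3-yl)-2,6,10-trimethyltrideca-2,6,10-trien-1-yl]-4-hydroxy-3-methylfuran-2(5H)-one (the target), via keto ester dilithium dienolate 12 (not isolated), via dilithium alkoxide enolate 13 (not isolated)
Conditions: LiN(iPr)2 (2.1 equiv), THF, −78 → −20 °C; −78 °C, (−)-(2S,8aR)-(camphorsulfonyl)oxaziridine (1.05 equiv), 1 h; EtOH (2 equiv), → 23 °C, 2 h; cold 1 M HCl to pH 3
Reagents that add atoms: (−)-(2S,8aR)-(camphorsulfonyl)oxaziridine [(1R)-(−)-(10-camphorsulfonyl)oxaziridine], CC1(C)[C@H]2CC[C@@]13CS(=O)(=O)N4O[C@]34C2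
Why: Proposed new method: the second deprotonation puts a carbanion at C4 of the keto ester (the future ring C5) that is far more nucleophilic than the stabilised enolate, the four neutral alkenes or the furan, so it alone attacks the electrophilic oxygen of the N-sulfonyloxaziridine (SN2 at oxygen, then loss of the hindered sulfonimine), the camphor scaffold shielding one face of the (Z)-configured dienolate terminus so that the (2S,8aR) reagent is expected to give the (R) carbinol; the γ-alkoxide then closes onto the ethyl ester (5-exo-trig lactonisation, eased by the ethanol proton shuttle) to the tetronate, whose C5–H is not acidic as the anion, so the new stereocenter is kept; this reproduces the presumed biosynthetic C21 hydroxylation and lactonisation, and the closest known reaction types are Davis asymmetric enolate hydroxylation, γ-functionalisation of Weiler dianions and base-mediated cyclisation of γ-hydroxy β-keto esters to tetronic acids.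

## Compound list

1 | furan-3-ylmethanol | OCc1ccoc1 | starting material
2 | furan-3-ylmethyl methanesulfonate | CS(=O)(=O)OCc1ccoc1 | intermediate (not isolated)
3 | 3-(chloromethyl)furan | ClCc1ccoc1 | intermediate
4 | (2E,6E)-farnesyl bromide, (2E,6E)-1-bromo-3,7,11-trimethyldodeca-2,6,10-triene | CC(C)=CCC/C(C)=C/CC/C(C)=C/CBr | starting material
5 | (furan-3-ylmethyl)magnesium chloride | Cl[Mg]Cc1ccoc1 | intermediate (not isolated)
6 | 3-[(3E,7E)-4,8,12-trimethyltrideca-3,7,11-trien-1-yl]furan (ambliofuran) | CC(C)=CCC/C(C)=C/CC/C(C)=C/CCc1ccoc1 | intermediate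
7 | (2E,6E,10E)-13-(furan-3-yl)-2,6,10-trimethyltrideca-2,6,10-trien-1-ol | OC/C(C)=C/CC/C(C)=C/CC/C(C)=C/CCc1ccoc1 | intermediate
8 | 3-[(3E,7E,11E)-13-bromo-4,8,12-trimethyltrideca-3,7,11-trien-1-yl]furan | BrC/C(C)=C/CC/C(C)=C/CC/C(C)=C/CCc1ccoc1 | intermediate
9 | ethyl 2-methyl-3-oxobutanoate | CCOC(=O)C(C)C(C)=O | starting material
10 | dilithium 1-ethoxy-2-methylbuta-1,3-diene-1,3-diolate (dianion of 9, carbanion at the terminal carbon) | [Li+].[Li+].C=C([O-])C(C)=C([O-])OCC | intermediate (not isolated)
11 | ethyl (6E,10E,14E)-17-(furan-3-yl)-2,6,10,14-tetramethyl-3-oxoheptadeca-6,10,14-trienoate (C2 unassigned, mixture) | CCOC(=O)C(C)C(=O)CC/C(C)=C/CC/C(C)=C/CC/C(C)=C/CCc1ccoc1 | intermediate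
12 | dilithium (6E,10E,14E)-1-ethoxy-17-(furan-3-yl)-2,6,10,14-tetramethylheptadeca-1,3,6,10,14-pentaene-1,3-diolate (dianion of 11, carbanion at C4) | [Li+].[Li+].CCOC([O-])=C(C)C([O-])=CC/C(C)=C/CC/C(C)=C/CC/C(C)=C/CCc1ccoc1 | intermediate (not isolated)
13 | dilithium salt (C4 alkoxide, C1–C3 enolate) of ethyl (4R,6E,10E,14E)-17-(furan-3-yl)-4-hydroxy-2,6,10,14-tetramethyl-3-oxoheptadeca-6,10,14-trienoate | [Li+].[Li+].CCOC([O-])=C(C)C(=O)[C@H]([O-])C/C(C)=C/CC/C(C)=C/CC/C(C)=C/CCc1ccoc1 | intermediate (not isolated)
14 | (5R)-5-[(2E,6E,10E)-13-(furan-3-yl)-2,6,10-trimethyltrideca-2,6,10-trien-1-yl]-4-hydroxy-3-methylfuran-2(5H)-one | CC1=C(O)[C@@H](C/C(C)=C/CC/C(C)=C/CC/C(C)=C/CCc2ccoc2)OC1=O | target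

## Step count and risks

Total step count: 6. Longest linear sequence: 6 steps (1 → 3 → 6 → 7 → 8 → 11 → 14); compounds 4 and 9 enter at steps 2 and 5.

The three steps most likely to fail:

**Step 6 (hydroxylation and lactonisation of the dianion).** The facial selectivity on a β-keto ester dianion is untested, a second hydroxylation at C2 is possible if the oxidant is overcharged, and ring closure may lag. The ee would be read by chiral HPLC on 14.

The fallback sets out from 8 and comes back at 14. It replaces the C–O bond formation by an auxiliary-controlled C–C bond formation and closes the ring by Dieckmann condensation. The sodium enolate (NaN(SiMe3)2, THF, −78 °C) of the glycolate imide (S)-4-benzyl-3-[(4-methoxybenzyloxy)acetyl]oxazolidin-2-one F1 (one acylation from the commercial auxiliary) is alkylated with 8 to give the (2R)-alkylated imide F2. The bromide enters anti to the benzyl group of the chelated (Z)-enolate (Evans–Crimmins glycolate alkylation). MeOMgBr in MeOH at 0 °C exchanges the auxiliary for methoxide to give the (2R)-PMB-oxy methyl ester F3. DDQ in CH2Cl2/pH 7 buffer at 0 °C removes the PMB group to give the (2R)-hydroxy methyl ester F4. Propionic anhydride/DMAP gives the (2R)-propanoyloxy methyl ester F5. LiN(SiMe3)2 (2.5 equiv), THF, −78 → 0 °C then closes the ring to 14 with the stereocenter untouched.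

**Step 3 (SeO2 oxidation of 6).** Three similar trisubstituted alkenes and a furan face the oxidant, so site selectivity and yield may be poor.

The fallback sets out from 3 (as its Grignard reagent 5, made as in step 2) and comes back at 7. The oxidation is done before the furan is attached. Purchased (2E,6E)-farnesyl acetate F6 is oxidised with SeO2 (cat.)/t-BuOOH, where the acetate deactivates the proximal alkene, to (2E,6E,10E)-12-hydroxyfarnesyl acetate F7. Then 5 (2.5 equiv, the first equivalent taken up by the hydroxyl) with Li2CuCl4 (cat.) in THF at 0 °C displaces the allylic acetate to give 7.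

**Step 2 (furylmethyl Grignard coupling).** Wurtz dimerisation of the furylmethyl halide and SN2′ attack on the farnesyl unit can erode the yield.

The fallback sets out from 4 and 3 and comes back at 6. It inverts the polarity so that the furan piece is the electrophile. Compound 4 and PhSO2Na in DMF give (2E,6E)-farnesyl phenyl sulfone F8. Its lithio derivative (n-BuLi, THF, −78 °C, formed before any furan is present) is alkylated with 3 to give the furylmethylated sulfone F9. Reductive desulfonylation with LiBHEt3 and PdCl2(dppp) (5 mol %) in THF at 0 °C, which keeps alkene position and geometry, gives 6.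

## Further compounds

F1 | step 6 | (S)-4-benzyl-3-[(4-methoxybenzyloxy)acetyl]oxazolidin-2-one | COc1ccc(COCC(=O)N2[C@@H](Cc3ccccc3)COC2=O)cc1
F2 | step 6 | (S)-4-benzyl-3-[(2R,4E,8E,12E)-15-(furan-3-yl)-2-(4-methoxybenzyloxy)-4,8,12-trimethylpentadeca-4,8,12-trienoyl]oxazolidin-2-one | COc1ccc(CO[C@H](C/C(C)=C/CC/C(C)=C/CC/C(C)=C/CCc2ccoc2)C(=O)N2[C@@H](Cc3ccccc3)COC2=O)cc1
F3 | step 6 | methyl (2R,4E,8E,12E)-15-(furan-3-yl)-2-(4-methoxybenzyloxy)-4,8,12-trimethylpentadeca-4,8,12-trienoate | COc1ccc(CO[C@H](C/C(C)=C/CC/C(C)=C/CC/C(C)=C/CCc2ccoc2)C(=O)OC)cc1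
F4 | step 6 | methyl (2R,4E,8E,12E)-15-(furan-3-yl)-2-hydroxy-4,8,12-trimethylpentadeca-4,8,12-trienoate | O[C@H](C/C(C)=C/CC/C(C)=C/CC/C(C)=C/CCc1ccoc1)C(=O)OC
F5 | step 6 | methyl (2R,4E,8E,12E)-15-(furan-3-yl)-4,8,12-trimethyl-2-(propanoyloxy)pentadeca-4,8,12-trienoate | CCC(=O)O[C@H](C/C(C)=C/CC/C(C)=C/CC/C(C)=C/CCc1ccoc1)C(=O)OC
F6 | step 3 | (2E,6E)-farnesyl acetate, (2E,6E)-3,7,11-trimethyldodeca-2,6,10-trien-1-yl acetate (purchased) | CC(C)=CCC/C(C)=C/CC/C(C)=C/COC(C)=O
F7 | step 3 | (2E,6E,10E)-12-hydroxy-3,7,11-trimethyldodeca-2,6,10-trien-1-yl acetate | OC/C(C)=C/CC/C(C)=C/CC/C(C)=C/COC(C)=O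
F8 | step 2 | [(2E,6E)-3,7,11-trimethyldodeca-2,6,10-trien-1-yl]sulfonylbenzene | CC(C)=CCC/C(C)=C/CC/C(C)=C/CS(=O)(=O)c1ccccc1
F9 | step 2 | 3-[(3E,7E)-4,8,12-trimethyl-2-(phenylsulfonyl)trideca-3,7,11-trien-1-yl]furan (racemic) | CC(C)=CCC/C(C)=C/CC/C(C)=C/C(Cc1ccoc1)S(=O)(=O)c1ccccc1
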